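## The problem

1. With biogenetic numbering the target is an elemane lactone. The cyclohexane is C5–C10; C10 carries the methyl C14 and the vinyl group C1=C2; C5 carries the acrylic acid C4(=C3)–C15; C7 carries C11(=C13)–C12, which closes a trans-fused γ-lactone on O6; O8 carries the tiglate.
2. Five stereocentres are contiguous (C10, C5, C6, C7, C8); four ring substituents are equatorial, and the C10 methyl and the C8 acyloxy group are syn-diaxial.
3. C10 is quaternary, and methyl and vinyl differ too little in size for a reagent to tell them apart on a ring, so C10 must be set by transfer from a defined alkene geometry, together with its neighbour C5.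
4. The feature that allows this: C6–C5–C4(=C3)–C15 is the carbon skeleton of itaconic acid, and C2=C1–C10–C5–C6 is a pent-4-enoyl unit once C6 is written as a carboxyl carbon, which is the product pattern of an ester enolate Claisen rearrangement of an allyl itaconate.
5. The same pattern recurs on the other side of C6: C8–C7–C11(=C13)–C12 is a 2-methylene-4-oxobutanoate if C8 is a ketone, which makes C7 acidic and lets the C6–C7 bond and the lactone form in one aldol event.
6. The axial C10 methyl decides the rest: it blocks axial hydride approach to a C8 ketone (giving the wanted axial 8β-oxygen) but would do the same to a C6 ketone (giving the wrong epimer), so O6 must come from an aldehyde during C–C bond formation.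
7. Both 1-carboxyvinyl groups can lactonise on O6 and C12 can also reach O8, so the three acyl groups must be told apart by their esters.
8. Three Michael acceptors, the 1,5-diene, and the enolisable centres C5 and C7 rule out strong base, heat and nucleophilic reagents late in the route.

## Retrosynthesis

**20 ⇒ 19 ⇒ 17 + 18.** The last bonds made are O–H of the C15 acid (20 from tert-butyl ester 19) and O8–acyl (19 from alcohol 17 and tigloyl chloride 18). Acidolysis is preferred to saponification, which lactone, tiglate and Michael acceptors would not survive. Acylating after the lactone is closed leaves no choice between O6 and O8. The simplification is small; the forward steps need only be non-basic and non-nucleophilic.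

**17 ⇒ 16.** The C8–H bond is cut, giving ketone 16. Carrying an sp3 C8 oxygen from the start would mean setting it in an open chain with no controller nearby. In 16 the axial C10 methyl should steer hydride to the equatorial trajectory, and the same ketone makes C7 nucleophilic one step earlier. The forward step needs a bulky hydride that does not add in conjugate fashion.

**16 ⇒ 12.** C6–C7 and O6–C12 are cut together: an intramolecular aldol addition of the C8 ketone (through C7) to a C6 aldehyde, followed by lactonisation. The neighbouring cut C7–C8 (C6 ketone donor, C8 aldehyde) would leave O6 as a ketone to be reduced against the axial methyl and would put the lactone on O8. Keto aldehyde 12 is open-chain with only C5 and C10 as stereocentres, so two rings and two stereocentres are gained. The forward step needs enolisation at C7 (not C5 or C9), chair closure with the C5 substituent equatorial, and lactonisation onto the methyl ester, not the tert-butyl ester.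

**12 ⇒ 11 ⇒ 9 + 10, and 9 ⇒ 8.** C7–C8 is cut. Keto aldehyde 12 comes from diol 11 by double oxidation. Diol 11 comes from lactol 9 (the C8 aldehyde) and methyl 2-(bromomethyl)acrylate 10, which delivers C7, C11, C12 and C13 at the final oxidation level; the Barbier reaction runs on the unprotected lactol. Lactol 9 comes from alkynol 8 by anti-Markovnikov hydration. The ethynyl group on C10 is the masked C9H2–C8HO arm: it needs no protecting group, is inert in the Claisen step, and is already present in the commercial enynol 1. The forward steps need alkyne-selective hydration beside three alkenes, and allylation faster than lactonisation onto O8.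

**8 ⇒ 6 ⇒ 4 ⇒ 3 ⇒ 1 + 2.** C5–C10 is cut. Alcohol 8 is the reduced form of acid 6, which is the Claisen product of ester 4. Ester 4 is made by opening itaconic anhydride 2 with enynol 1 (half ester 3) and capping C15 as the tert-butyl ester. A Cope cut of the same bond needs a ten-membered ring; the Claisen cut needs only an ester of two commercial compounds. Ester 4 is achiral, and acid 6 holds the quaternary carbon, its neighbour, the vinyl group and the intact acrylate. The forward step needs E(O) ketene acetal geometry, a chair array and reagent control of the absolute sense.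

## Roads not taken

Alternative 1: keep the ring and add the substituents (the route most would draw first).
- Cut: C10–C1, then C5–C4 and C7–C11.
- Forward: (CH2=CH)2CuLi adds to enone A1 trans to the silyloxy group to give ketone A2; enolate alkylations with a haloacetate at C5 and C7, reduction of the C6 ketone, lactonisation and two α-methylenations follow.
- Why not: the C6 ketone sits syn to the axial C10 methyl and between two substituted carbons, so hydride should enter equatorially and give the axial 6β-alcohol, the wrong epimer. The two acetate arms at C5 and C7 are near-equivalent toward O6. Enolisation toward C7 risks β-elimination of the C8 oxygen. Both acrylate units are built late and stepwise, whereas the chosen plan brings them in intact.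

Alternative 2: biomimetic Cope rearrangement.
- Cut: C5–C10 as a [3,3] shift, leading back to germacranolide A3.
- Forward: heat the ten-membered diene.
- Why not: A3 already contains C6, C7, C8, the lactone and the tiglate inside a strained medium ring with two trans double bonds, so the precursor is harder to make than the target. The equilibrium and the temperature needed also threaten the tiglate and the Michael acceptors. The Claisen version forms the same bond from an acyclic ester.

Alternative 3: dearomatisation.
- Cut: map C6-O, C8-O and C10 onto 3,5-dimethoxybenzoic acid A4; Birch reductive methylation and conversion of the carboxyl into vinyl give the prochiral dione A5.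
- Forward key step: an enantiotopic-group-selective reaction on A5.
- Why not: C10 would have to be distinguished by telling two ring CH2–C=O arms apart from a remote methyl/vinyl pair, for which no reliable control exists on an enolised 2-substituted dione. The two carbonyls then need opposite reductions (equatorial at C6, axial at C8), and the acrylate must be attached at the hindered C5. The step count exceeds the chosen route before any stereocentre is secured.

Key step: step 3

Assumption: the (4R,5R)-bromoborane is taken to give the (2R,3S) acid 6 through the E(O) boron ketene acetal; if the sense of induction is the opposite, the (4S,5S)-reagent is used and nothing else changes.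

## Route

Step 1
Reactants: 1 (E)-3-methylpent-2-en-4-yn-1-ol; 2 itaconic anhydride
Product: 3 2-methylidene-4-{[(2E)-3-methylpent-2-en-4-yn-1-yl]oxy}-4-oxobutanoic acid
Conditions: toluene, 60 °C, no base
Reagents that add atoms: none
Why: Alcoholysis of a cyclic anhydride: the alcohol should attack the CH2-bound carbonyl, which is unconjugated and less hindered, giving the 4-ester with the conjugated acid free; without base the exocyclic double bond should not move into conjugation.

Step 2
Reactants: 3 half ester
Product: 4 1-tert-butyl 4-[(2E)-3-methylpent-2-en-4-yn-1-yl] 2-methylidenebutanedioate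
Conditions: O-tert-butyl-N,N′-diisopropylisourea (2.5 equiv), CH2Cl2, 23 °C
Reagents that add atoms: O-tert-butyl-N,N′-diisopropylisourea, CC(C)N=C(NC(C)C)OC(C)(C)C
Why: Esterification of a carboxylic acid by an O-alkylisourea under neutral conditions; the tert-butyl ester is chosen because it cannot lactonise onto O6 later and is removed by acid alone in the last step.

Step 3
Reactants: 4 allyl itaconate diester
Product: 6 (2R,3S)-2-[1-(tert-butoxycarbonyl)ethenyl]-3-ethynyl-3-methylpent-4-enoic acid, via boron ketene acetal 5 (not isolated)
Conditions: (4R,5R)-2-bromo-1,3-bis{[3,5-bis(trifluoromethyl)phenyl]sulfonyl}-4,5-diphenyl-1,3,2-diazaborolidine (1.2 equiv, freshly prepared), Et3N (3 equiv), toluene/hexane, −78 °C; then −20 → 4 °C; aqueous work-up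
Reagents that add atoms: none
Why: The boron reagent binds the carbonyl of the allyl ester (the only ester with α-hydrogens), Et3N removes the doubly activated H-5, and ketene acetal 5 should form with the acrylate unit trans to O–B, the geometry this reagent type gives with alkyl esters in hydrocarbon solvent. On warming, a concerted suprafacial [3,3] shift (ester enolate, Ireland–Claisen rearrangement) through a chair forms C5–C10, breaks C2–O, creates the vinyl group C1=C2 and carries the 1-(tert-butoxycarbonyl)vinyl group over untouched. The closest known reaction type is the enantioselective boron-mediated ester enolate Claisen rearrangement of E-3,3-disubstituted allyl esters of β,γ-unsaturated acids. No ring is closed. C10 is set by the E geometry of the enyne: ethynyl is trans to C2 and pseudo-equatorial, methyl pseudo-axial, so methyl, vinyl and the two-carbon arm are told apart by position on the alkene, not by size. C5 is set relative to C10 by the ketene acetal geometry (acrylate pseudo-axial), which gives the 5R,10S relationship of the target. The absolute sense comes from the C2-symmetric diazaborolidine, which shields one face of the ketene acetal. The step needs α- rather than γ-bonding of the dienolate (only the α-carbon reaches C10 in a six-membered array), a chair rather than a boat, and no enolisation elsewhere (the tert-butyl ester has no α-hydrogen and an amine does not deprotonate the alkyne).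

Step 4
Reactants: 6 Claisen acid
Product: 8 tert-butyl (3R,4S)-4-ethynyl-3-(hydroxymethyl)-4-methyl-2-methylidenehex-5-enoate, via acyl imidazolide 7 (not isolated)
Conditions: 1,1′-carbonyldiimidazole, THF, 23 °C; then NaBH4, THF/H2O, 0 °C
Reagents that add atoms: none
Why: Activation as the acyl imidazolide and NaBH4 reduction should convert the hindered acid into the primary alcohol without touching the tert-butyl acrylate, the alkyne or the alkenes; C5 is not enolised under these conditions.

Step 5
Reactants: 8 alkynol
Product: 9 tert-butyl 2-[(3R,4S)-4-ethenyl-6-hydroxy-4-methyloxan-3-yl]prop-2-enoate (lactol, both anomers)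
Conditions: CpRu(MeCN)3PF6 (5 mol %), 5,5′-bis(trifluoromethyl)-2,2′-bipyridine (5 mol %), N-methylpyrrolidone/H2O, 25 °C
Reagents that add atoms: water, O
Why: Ruthenium-catalysed anti-Markovnikov hydration of a terminal alkyne through a vinylidene: water adds to the terminal carbon C8 and the aldehyde is trapped by the C6 hydroxyl as the six-membered lactol; alkenes cannot form vinylidenes, and the vinyl group has no allylic hydrogen to isomerise.

Step 6
Reactants: 9 lactol; 10 methyl 2-(bromomethyl)prop-2-enoate
Product: 11 1-tert-butyl 9-methyl (3R,4S)-4-ethenyl-6-hydroxy-3-(hydroxymethyl)-4-methyl-2,8-dimethylidenenonanedioate (both epimers at the new carbinol C8)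
Conditions: In powder, THF/H2O (1:1), 23 °C; neutral work-up, used at once
Reagents that add atoms: none
Why: Indium-mediated Barbier allylation in water: the allylindium reagent from 10 adds through its γ-carbon to the aldehyde in equilibrium with the lactol, forming C7–C8 and delivering the complete C11(=C13)–C12 acrylate. The new C8 carbinol needs no control because it is oxidised next, and the neutral medium should keep the hydroxy ester from lactonising onto O8.

Step 7
Reactants: 11 diol
Product: 12 1-tert-butyl 9-methyl (3R,4S)-4-ethenyl-3-formyl-4-methyl-2,8-dimethylidene-6-oxononanedioate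
Conditions: (COCl)2, DMSO, CH2Cl2, −78 °C; i-Pr2NEt, −78 → −40 °C; cold pH 7 buffer; used crude
Reagents that add atoms: none
Why: Swern oxidation: both hydroxyls become alkoxysulfonium salts before base is added, so the C6 aldehyde and the C8 ketone appear together and no lactol is left to be over-oxidised to a lactone. The hindered amine and cold quench are meant to leave C5 untouched.

Step 8
Reactants: 12 keto aldehyde
Product: 16 tert-butyl 2-[(3aS,6S,7R,7aR)-6-ethenyl-6-methyl-3-methylidene-2,4-dioxooctahydro-1-benzofuran-7-yl]prop-2-enoate, via silyl dienol ether 13 (not isolated), via silyl ether aldol 14 (not isolated), via hydroxy keto diester 15 (not isolated)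
Conditions: TMSOTf (2.2 equiv), i-Pr2NEt (2.5 equiv), CH2Cl2, −78 °C; then 1 M HCl, THF, 0 °C; then camphorsulfonic acid (10 mol %), CH2Cl2, 23 °C
Reagents that add atoms: none
Why: Soft enolisation with a silyl triflate and a hindered amine should take the doubly activated, unhindered C7 methylene (not the buried tertiary H-5 or the neopentyl C9) to the Z silyl dienol ether, which adds through C7 to the silyl-activated aldehyde in an intramolecular Mukaiyama aldol reaction (6-enolendo-exo-trig). In the chair-like closure the C5 substituent and the new C6–O and C7–C11 bonds are equatorial and the aldehyde oxygen avoids the axial C10 methyl, which gives the 6α-oxygen and 7β-carbon of the target. Acid then frees O6, which displaces methanol from the methyl ester only (the tert-butyl ester does not transesterify), closing the trans-fused α-methylene-γ-butyrolactone.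

Step 9
Reactants: 16 keto lactone
Product: 17 tert-butyl 2-[(3aR,4R,6S,7R,7aR)-6-ethenyl-4-hydroxy-6-methyl-3-methylidene-2-oxooctahydro-1-benzofuran-7-yl]prop-2-enoate
Conditions: LiAlH(Ot-Bu)3, THF, −78 → −40 °C; AcOH quench at −78 °C
Reagents that add atoms: none
Why: Hydride reduction of a cyclohexanone under steric approach control: the axial trajectory on the β face is blocked by the syn-axial C10 methyl, so the bulky aluminium hydride should enter equatorially and give the axial 8β (8R) alcohol. This reagent does not add in conjugate fashion and should leave lactone and esters alone at low temperature.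

Step 10
Reactants: 17 8β-alcohol; 18 (E)-2-methylbut-2-enoyl chloride (tigloyl chloride)
Product: 19 tert-butyl 2-[(3aR,4R,6S,7R,7aR)-6-ethenyl-6-methyl-3-methylidene-4-{[(2E)-2-methylbut-2-enoyl]oxy}-2-oxooctahydro-1-benzofuran-7-yl]prop-2-enoate
Conditions: pyridine, 4-(dimethylamino)pyridine (cat.), CH2Cl2, 0 → 23 °C
Reagents that add atoms: none
Why: Nucleophile-catalysed acylation of the secondary alcohol by the acid chloride; pyridine instead of a trialkylamine avoids deprotonation of the acyl chloride to a vinylketene (loss of the E-2-ene), and prompt acylation keeps O8 from attacking the lactone carbonyl.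

Step 11
Reactants: 19 tert-butyl ester
Product: 20 2-[(3aR,4R,6S,7R,7aR)-6-ethenyl-6-methyl-3-methylidene-4-{[(2E)-2-methylbut-2-enoyl]oxy}-2-oxooctahydro-1-benzofuran-7-yl]prop-2-enoic acid (CNP0256928.1)
Conditions: CF3CO2H/CH2Cl2 (1:4), 0 → 23 °C
Reagents that add atoms: none
Why: Acidolysis of the tert-butyl ester (loss of isobutene through the tert-butyl cation) frees the C15 acid without base or nucleophile, so lactone, tiglate, Michael acceptors and all stereocentres should be unaffected.

## Compound list

1 | (E)-3-methylpent-2-en-4-yn-1-ol | C#C/C(C)=C/CO | starting material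
2 | itaconic anhydride (3-methylideneoxolane-2,5-dione) | C=C1CC(=O)OC1=O | starting material
3 | 2-methylidene-4-{[(2E)-3-methylpent-2-en-4-yn-1-yl]oxy}-4-oxobutanoic acid | C=C(CC(=O)OC/C=C(\C)C#C)C(=O)O | intermediate
4 | 1-tert-butyl 4-[(2E)-3-methylpent-2-en-4-yn-1-yl] 2-methylidenebutanedioate | C=C(CC(=O)OC/C=C(\C)C#C)C(=O)OC(C)(C)C | intermediate
5 | boron ketene acetal of 4 (acrylate unit trans to O–B; (4R,5R)-diazaborolidine on oxygen) | C=C(C(=O)OC(C)(C)C)/C=C(/OB1N(S(=O)(=O)c2cc(C(F)(F)F)cc(C(F)(F)F)c2)[C@H](c2ccccc2)[C@@H](c2ccccc2)N1S(=O)(=O)c1cc(C(F)(F)F)cc(C(F)(F)F)c1)OC/C=C(\C)C#C | intermediate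
6 | (2R,3S)-2-[1-(tert-butoxycarbonyl)ethenyl]-3-ethynyl-3-methylpent-4-enoic acid | C=C[C@]([C@H](C(=C)C(=O)OC(C)(C)C)C(=O)O)(C)C#C | intermediate
7 | 1-acylimidazole of acid 6 | C=C[C@]([C@H](C(=C)C(=O)OC(C)(C)C)C(=O)n1ccnc1)(C)C#C | intermediate
8 | tert-butyl (3R,4S)-4-ethynyl-3-(hydroxymethyl)-4-methyl-2-methylidenehex-5-enoate | C=C[C@]([C@H](C(=C)C(=O)OC(C)(C)C)CO)(C)C#C | intermediate
9 | tert-butyl 2-[(3R,4S)-4-ethenyl-6-hydroxy-4-methyloxan-3-yl]prop-2-enoate (both anomers) | C=C[C@]1(C)CC(O)OC[C@H]1C(=C)C(=O)OC(C)(C)C | intermediate
10 | methyl 2-(bromomethyl)prop-2-enoate | C=C(CBr)C(=O)OC | starting material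
11 | 1-tert-butyl 9-methyl (3R,4S)-4-ethenyl-6-hydroxy-3-(hydroxymethyl)-4-methyl-2,8-dimethylidenenonanedioate (both carbinol epimers) | C=C[C@](C)(CC(O)CC(=C)C(=O)OC)[C@@H](CO)C(=C)C(=O)OC(C)(C)C | intermediate
12 | 1-tert-butyl 9-methyl (3R,4S)-4-ethenyl-3-formyl-4-methyl-2,8-dimethylidene-6-oxononanedioate | C=C[C@](C)(CC(=O)CC(=C)C(=O)OC)[C@@H](C=O)C(=C)C(=O)OC(C)(C)C | intermediate
13 | (6Z)-6-(trimethylsilyloxy)non-6-ene form of 12 (silyl dienol ether of the ketone toward C7) | C=C[C@](C)(C/C(O[Si](C)(C)C)=C/C(=C)C(=O)OC)[C@@H](C=O)C(=C)C(=O)OC(C)(C)C | intermediate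
14 | tert-butyl 2-[(1R,2R,3S,6S)-6-ethenyl-3-(3-methoxy-3-oxoprop-1-en-2-yl)-6-methyl-4-oxo-2-(trimethylsilyloxy)cyclohexyl]prop-2-enoate | C=C[C@]1(C)CC(=O)[C@@H](C(=C)C(=O)OC)[C@H](O[Si](C)(C)C)[C@H]1C(=C)C(=O)OC(C)(C)C | intermediate
15 | tert-butyl 2-[(1R,2R,3S,6S)-6-ethenyl-2-hydroxy-3-(3-methoxy-3-oxoprop-1-en-2-yl)-6-methyl-4-oxocyclohexyl]prop-2-enoate | C=C[C@]1(C)CC(=O)[C@@H](C(=C)C(=O)OC)[C@H](O)[C@H]1C(=C)C(=O)OC(C)(C)C | intermediate
16 | tert-butyl 2-[(3aS,6S,7R,7aR)-6-ethenyl-6-methyl-3-methylidene-2,4-dioxooctahydro-1-benzofuran-7-yl]prop-2-enoate | C=C[C@]1(C)CC(=O)[C@H]2C(=C)C(=O)O[C@@H]2[C@H]1C(=C)C(=O)OC(C)(C)C | intermediate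
17 | tert-butyl 2-[(3aR,4R,6S,7R,7aR)-6-ethenyl-4-hydroxy-6-methyl-3-methylidene-2-oxooctahydro-1-benzofuran-7-yl]prop-2-enoate | C=C[C@]1(C)C[C@@H](O)[C@H]2C(=C)C(=O)O[C@@H]2[C@H]1C(=C)C(=O)OC(C)(C)C | intermediate
18 | (E)-2-methylbut-2-enoyl chloride (tigloyl chloride) | C/C=C(\C)C(Cl)=O | starting material
19 | tert-butyl ester of the target (8β-tiglate) | C=C[C@]1(C)C[C@@H](OC(=O)/C(C)=C/C)[C@H]2C(=C)C(=O)O[C@@H]2[C@H]1C(=C)C(=O)OC(C)(C)C | intermediate
20 | 2-[(3aR,4R,6S,7R,7aR)-6-ethenyl-6-methyl-3-methylidene-4-{[(2E)-2-methylbut-2-enoyl]oxy}-2-oxooctahydro-1-benzofuran-7-yl]prop-2-enoic acid | C=C[C@]1(C)C[C@@H](OC(=O)/C(C)=C/C)[C@H]2C(=C)C(=O)O[C@@H]2[C@H]1C(=C)C(=O)O | target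

## Step count and risks

Total: 11 steps. Longest linear sequence: 11 steps (from 1).

**Step 3 (key step).**
- What may go wrong: incomplete geometric control in enolising a β,γ-unsaturated ester, which erodes the C5/C10 relationship; weak or opposite face selectivity; addition of residual B–Br across the terminal alkyne during the long reaction time; amine-induced migration of the itaconate double bond before enolisation.
- Fallback: set out from 4 and run the rearrangement without a chiral controller through the dicyclohexylboron ketene acetal ((c-C6H11)2BOTf, Et3N, same E(O) geometry, no B–Br bond). This gives the racemic acid, that is 6 together with its enantiomer (2S,3R)-acid F1. The mixture is converted (pivaloyl chloride, Et3N, LiCl, (S)-4-benzyl-2-oxazolidinone) into the N-acyl oxazolidinone of 6, imide F2, and the diastereomeric N-acyl oxazolidinone of F1, imide F3. These are separated by chromatography, which also removes any C5 epimers. LiBH4 in THF/H2O at 0 °C cleaves F2 reductively and returns the route at alcohol 8, making step 4 unnecessary.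

**Step 8.**
- What may go wrong: enolisation of the aldehyde at C5 before ring closure (loss of the C5/C10 relationship; H-5 is α to the formyl group and allylic to the acrylate); closure through the alternative chair; epimerisation at C7 or β-elimination of O6 once the keto lactone exists; early loss of the tert-butyl ester to the silyl triflate.
- Fallback: set out from lactol 9 and remove the allylic activation of H-5 by adding thiophenol (cat. Et3N) to the tert-butyl acrylate, giving the phenylthio adduct of 9, sulfide F4. Steps 6 to 8 then pass through the phenylthio adduct of 11, diol F5, the phenylthio adduct of 12, keto aldehyde F6, and the phenylthio adduct of 16, keto lactone F7. Oxidation (mCPBA, −78 °C) to the sulfoxide of F7, sulfoxide F8, and thermal syn-elimination (toluene, 90 °C) restore the C4=C3 bond and return the route at keto lactone 16.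

**Step 5.**
- What may go wrong: metal-mediated coupling of the alkyne with one of the alkenes at the cationic ruthenium centre; slow vinylidene formation at the neopentyl-type alkyne; catalyst inhibition by the chelating hydroxy enyne.
- Fallback: set out from 8 and use the hydroxyl as the nucleophile. Endo-selective cycloisomerisation with W(CO)6 (cat.), Et3N, THF under irradiation should give the cyclic enol ether tert-butyl 2-[(3R,4S)-4-ethenyl-4-methyl-3,4-dihydro-2H-pyran-3-yl]prop-2-enoate, dihydropyran F9. Mild acid hydration (pyridinium p-toluenesulfonate, THF/H2O) converts F9 into lactol 9.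

**Step 9.**
- What may go wrong: insufficient face selectivity of hydride delivery; attack of the new C8 alkoxide on the lactone carbonyl (lactone migration from O6 to O8); enolisation toward C7 with epimerisation.
- Fallback: set out from 16 and replace substrate control by reagent control. Reduction with (S)-2-methyl-CBS-oxazaborolidine and catecholborane should give the 8R carbinol by the usual large/small model (C7 large, C9 small); the medium is non-basic and never generates a free alkoxide. This returns the route at 17 with no new intermediate.

## Further compounds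

F1 | step 3 | (2S,3R)-2-[1-(tert-butoxycarbonyl)ethenyl]-3-ethynyl-3-methylpent-4-enoic acid (enantiomer of 6) | C=C[C@@]([C@@H](C(=C)C(=O)OC(C)(C)C)C(=O)O)(C)C#C
F2 | step 3 | N-acyl derivative of (S)-4-benzyl-1,3-oxazolidin-2-one from acid 6 | C=C[C@]([C@H](C(=C)C(=O)OC(C)(C)C)C(=O)N1C(=O)OC[C@@H]1Cc1ccccc1)(C)C#C
F3 | step 3 | N-acyl derivative of (S)-4-benzyl-1,3-oxazolidin-2-one from acid F1 | C=C[C@@]([C@@H](C(=C)C(=O)OC(C)(C)C)C(=O)N1C(=O)OC[C@@H]1Cc1ccccc1)(C)C#C
F4 | step 8 | phenylthio adduct of lactol 9 (PhS on C3, both C4 epimers) | C=C[C@]1(C)CC(O)OC[C@H]1C(CSc1ccccc1)C(=O)OC(C)(C)C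
F5 | step 8 | phenylthio adduct of diol 11 | C=C[C@](C)(CC(O)CC(=C)C(=O)OC)[C@@H](CO)C(CSc1ccccc1)C(=O)OC(C)(C)C
F6 | step 8 | phenylthio adduct of keto aldehyde 12 | C=C[C@](C)(CC(=O)CC(=C)C(=O)OC)[C@@H](C=O)C(CSc1ccccc1)C(=O)OC(C)(C)C
F7 | step 8 | phenylthio adduct of keto lactone 16 | C=C[C@]1(C)CC(=O)[C@H]2C(=C)C(=O)O[C@@H]2[C@H]1C(CSc1ccccc1)C(=O)OC(C)(C)C
F8 | step 8 | sulfoxide of F7 | C=C[C@]1(C)CC(=O)[C@H]2C(=C)C(=O)O[C@@H]2[C@H]1C(CS(=O)c1ccccc1)C(=O)OC(C)(C)C
F9 | step 5 | tert-butyl 2-[(3R,4S)-4-ethenyl-4-methyl-3,4-dihydro-2H-pyran-3-yl]prop-2-enoate | C=C[C@]1(C)C=COC[C@H]1C(=C)C(=O)OC(C)(C)C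
F0 | step 9 | none | none
A1 | alternative 1 | (5R)-5-[(tert-butyldimethylsilyl)oxy]-3-methylcyclohex-2-en-1-one | CC1=CC(=O)C[C@H](O[Si](C)(C)C(C)(C)C)C1
A2 | alternative 1 | (3R,5R)-3-ethenyl-3-methyl-5-[(tert-butyldimethylsilyl)oxy]cyclohexan-1-one | C=C[C@]1(C)C[C@@H](O[Si](C)(C)C(C)(C)C)CC(=O)C1
A3 | alternative 2 | 8β-tigloyloxygermacra-1(10),4,11(13)-trien-12,6α-olid-15-oic acid, both ring double bonds trans within the ring | C/C1=C\CC/C(C(=O)O)=C/[C@H]2OC(=O)C(=C)[C@@H]2[C@H](OC(=O)/C(C)=C/C)C1
A4 | alternative 3 | 3,5-dimethoxybenzoic acid | COc1cc(OC)cc(c1)C(=O)O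
A5 | alternative 3 | 5-ethenyl-5-methylcyclohexane-1,3-dione | C=CC1(C)CC(=O)CC(=O)C1
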